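The C3–C4 bond of the pyranone ring (ring C) is the disconnection on which the route rests. C3 sits between the aryl-bearing ether carbon C2 and the C4 ketone, so this bond can be read as the C3=C4 double bond of the C4 silyl enol ether and made by ring-closing metathesis. In one operation the key step closes ring C and delivers C4 at the ketone oxidation level without touching C2. Its precursor is an aryl 1-arylallyl ether in which C2 is already S (iridium-catalysed allylic etherification) and in which ring A carries, ortho to the ether oxygen, the tert-butyldimethylsilyl enol ether of an acetyl group.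

Key step: step 6

Assumption: flavanone numbering (O1, C2, C3, C4; ring A = trimethoxybenzo ring, ring B = dimethoxyphenyl ring, ring C = pyranone) is used for all intermediates. The (Sa,Sc,Sc) phosphoramidite is taken to give the S ether, as the accepted model for aryl-substituted allyl carbonates with oxygen nucleophiles predicts; its mirror image would be used if the correlation ran the other way.

Design remarks: the silyl enol ether is installed only after the etherification, so it never meets the aryloxide or the iridium catalyst. The tert-butyldimethylsilyl group is chosen so that the enol ether survives chromatography on Et3N-washed SiO2 and the warm metathesis. The aryloxide is used as its sodium salt and in excess, because the chelated ortho-acyl phenoxide is a sluggish nucleophile.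

Step 1
Reactants: 1 3,4,5-trimethoxyphenol
Product: 3 1-(6-hydroxy-2,3,4-trimethoxyphenyl)ethan-1-one, via difluoroboron chelate 2 (not isolated)
Conditions: AcOH, BF3·OEt2, 85 °C; then H2O, rt
Reagents that add atoms: acetic acid, CC(=O)O
Why: BF3-mediated Friedel–Crafts (Fries-type) C-acylation of a phenol can only strike one of the two equivalent free carbons ortho to the hydroxyl of 1, and the ketone is held as its BF2 chelate 2, which blocks a second acylation and is hydrolysed on aqueous work-up.

Step 2
Reactants: 4 (E)-3-(3,4-dimethoxyphenyl)prop-2-enoic acid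
Product: 6 (E)-3-(3,4-dimethoxyphenyl)prop-2-en-1-ol, via mixed carbonic anhydride 5 (not isolated)
Conditions: ClCO2Et, Et3N, THF, −10 °C; then NaBH4, H2O, 0 °C → rt
Reagents that add atoms: none
Why: Mixed-anhydride activation followed by borohydride reduction: hydride attacks the acyl carbonyl of 5 and then the aldehyde in a 1,2 sense, which should leave the conjugated E alkene intact.

Step 3
Reactants: 6 (E)-3-(3,4-dimethoxyphenyl)prop-2-en-1-ol
Product: 7 (E)-3-(3,4-dimethoxyphenyl)prop-2-en-1-yl methyl carbonate
Conditions: ClCO2Me, pyridine, CH2Cl2, 0 °C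
Reagents that add atoms: methyl chloroformate, COC(=O)Cl
Why: Pyridine-promoted O-acylation of a primary allylic alcohol with a chloroformate is a routine carbonate formation that leaves the alkene geometry unchanged.

Step 4
Reactants: 3 1-(6-hydroxy-2,3,4-trimethoxyphenyl)ethan-1-one; 7 (E)-3-(3,4-dimethoxyphenyl)prop-2-en-1-yl methyl carbonate
Product: 9 1-(2-{[(1S)-1-(3,4-dimethoxyphenyl)prop-2-en-1-yl]oxy}-4,5,6-trimethoxyphenyl)ethan-1-one, via sodium 2-acetyl-3,4,5-trimethoxyphenolate 8 (not isolated)
Conditions: 3 (1.5 equiv), NaH, THF, 0 °C; then 7, [Ir(cod)Cl]2 (2 mol%), (Sa,Sc,Sc)-O,O'-(1,1'-binaphthyl-2,2'-diyl) N,N-bis(1-phenylethyl)phosphoramidite (4 mol%, preactivated with n-PrNH2), THF, rt, stopped when 7 is consumed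
Reagents that add atoms: none
Why: Iridium-catalysed asymmetric allylic etherification: 7 ionises to an allyliridium complex that aryloxide 8 attacks at the aryl-substituted terminus anti to the metal, giving the branched ether, and the cyclometalated (Sa,Sc,Sc) phosphoramidite fixes the face of attack and so sets the new stereocentre (the future C2) as S.

Step 5
Reactants: 9 1-(2-{[(1S)-1-(3,4-dimethoxyphenyl)prop-2-en-1-yl]oxy}-4,5,6-trimethoxyphenyl)ethan-1-one
Product: 10 tert-butyl({1-[2-{[(1S)-1-(3,4-dimethoxyphenyl)prop-2-en-1-yl]oxy}-4,5,6-trimethoxyphenyl]ethenyl}oxy)dimethylsilane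
Conditions: TBSOTf, Et3N, CH2Cl2, −78 → 0 °C; chromatography on Et3N-washed SiO2
Reagents that add atoms: tert-butyldimethylsilyl trifluoromethanesulfonate, CC(C)(C)[Si](C)(C)OS(=O)(=O)C(F)(F)F
Why: Soft enolisation of an aryl methyl ketone (O-silylation by the silyl triflate, then deprotonation of the only enolisable position by Et3N) should give the terminal silyl enol ether in a medium that stays basic, so the benzylic allylic ether and C2 are not disturbed.

Step 6
Reactants: 10 tert-butyl({1-[2-{[(1S)-1-(3,4-dimethoxyphenyl)prop-2-en-1-yl]oxy}-4,5,6-trimethoxyphenyl]ethenyl}oxy)dimethylsilane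
Product: 11 (2S)-4-(tert-butyldimethylsilyloxy)-2-(3,4-dimethoxyphenyl)-5,6,7-trimethoxy-2H-chromene
Conditions: RuCl2(=CHPh)(H2IMes)(PCy3) (second-generation Grubbs catalyst, 5 mol%), 1,4-benzoquinone (10 mol%), degassed PhMe (0.005 M), 60 °C
Reagents that add atoms: none
Why: This is ring-closing olefin metathesis of a silyl enol ether, a known reaction class with second-generation ruthenium carbenes: the catalyst loads onto the monosubstituted vinyl group at C2, the resulting alkylidene adds across the 1,1-disubstituted enol ether in an intramolecular [2+2] step with ruthenium on the CH2 carbon, and cycloreversion expels the methylidene (lost as ethylene) and forms C3=C4. Ring C closes as a six-membered ring from a 1,7-diene, with the new double bond endocyclic and conjugated with ring A. No stereocentre is created, and C2, whose hydrogen takes no part, keeps the S configuration set in step 4. The step needs cyclisation to win over cross-metathesis dimerisation at the vinyl group and over ruthenium hydride-induced migration of the allylic double bond, which would destroy C2. High dilution, the ortho placement of both alkenes on ring A, the inability of the hindered enol ether to homodimerise, and 1,4-benzoquinone as hydride scavenger should secure this. The temperature stays far below that needed for an aromatic Claisen rearrangement of the allyl aryl ether.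

Step 7
Reactants: 11 (2S)-4-(tert-butyldimethylsilyloxy)-2-(3,4-dimethoxyphenyl)-5,6,7-trimethoxy-2H-chromene
Product: 12 (2S)-2-(3,4-dimethoxyphenyl)-5,6,7-trimethoxy-2,3-dihydro-4H-chromen-4-one
Conditions: 1 M aq HCl, THF, 0 °C
Reagents that add atoms: none
Why: Acid hydrolysis of a silyl enol ether: protonation at C3 gives a silyloxocarbenium ion that loses silicon to water, so the C4 ketone appears without a free enolate that could open ring C by β-elimination of the ring A phenoxide, and C2 stays S.

Compound list
1 | 3,4,5-trimethoxyphenol | COc1cc(O)cc(OC)c1OC | starting material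
2 | difluoroboron chelate of 3 (2,2-difluoro-5,6,7-trimethoxy-4-methyl-1,3,2-benzodioxaborinine, carbonyl O→B dative form; formed in the flask) | CC1=[O+][B-](F)(F)Oc2cc(OC)c(OC)c(OC)c12 | intermediate
3 | 1-(6-hydroxy-2,3,4-trimethoxyphenyl)ethan-1-one | CC(=O)c1c(O)cc(OC)c(OC)c1OC | intermediate
4 | (E)-3-(3,4-dimethoxyphenyl)prop-2-enoic acid (3,4-dimethoxycinnamic acid) | COc1ccc(/C=C/C(=O)O)cc1OC | starting material
5 | (E)-3-(3,4-dimethoxyphenyl)prop-2-enoic ethyl carbonic anhydride (formed in the flask) | CCOC(=O)OC(=O)/C=C/c1ccc(OC)c(OC)c1 | intermediate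
6 | (E)-3-(3,4-dimethoxyphenyl)prop-2-en-1-ol | COc1ccc(/C=C/CO)cc1OC | intermediate
7 | (E)-3-(3,4-dimethoxyphenyl)prop-2-en-1-yl methyl carbonate | COC(=O)OC/C=C/c1ccc(OC)c(OC)c1 | intermediate
8 | sodium 2-acetyl-3,4,5-trimethoxyphenolate (formed in the flask) | CC(=O)c1c([O-])cc(OC)c(OC)c1OC.[Na+] | intermediate
9 | 1-(2-{[(1S)-1-(3,4-dimethoxyphenyl)prop-2-en-1-yl]oxy}-4,5,6-trimethoxyphenyl)ethan-1-one | COc1ccc([C@@H](Oc2cc(OC)c(OC)c(OC)c2C(C)=O)C=C)cc1OC | intermediate
10 | tert-butyl({1-[2-{[(1S)-1-(3,4-dimethoxyphenyl)prop-2-en-1-yl]oxy}-4,5,6-trimethoxyphenyl]ethenyl}oxy)dimethylsilane | COc1ccc([C@@H](Oc2cc(OC)c(OC)c(OC)c2C(=C)O[Si](C)(C)C(C)(C)C)C=C)cc1OC | intermediate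
11 | (2S)-4-(tert-butyldimethylsilyloxy)-2-(3,4-dimethoxyphenyl)-5,6,7-trimethoxy-2H-chromene | COc1ccc([C@@H]2C=C(O[Si](C)(C)C(C)(C)C)c3c(cc(OC)c(OC)c3OC)O2)cc1OC | intermediate
12 | (2S)-2-(3,4-dimethoxyphenyl)-5,6,7-trimethoxy-2,3-dihydro-4H-chromen-4-one, (2S)-5,6,7,3',4'-pentamethoxyflavanone | COc1ccc([C@@H]2CC(=O)c3c(cc(OC)c(OC)c3OC)O2)cc1OC | target

Total step count: 7. Longest linear sequence: 6 steps (steps 2 to 7, from 4).

Steps most likely to fail

Step 6. Ring closure may be too slow at the hindered, electron-rich 1,1-disubstituted enol ether. Catalyst decay, cross-metathesis dimerisation at the vinyl group, or hydride-induced double-bond migration with loss of C2 could then take over. The fallback leaves the route at 3 and rejoins it at 12; it sets C2 by asymmetric conjugate arylation of a chromone instead. Condensation of 3 with N,N-dimethylformamide dimethyl acetal (PhMe, 90 °C) should give (E)-3-(dimethylamino)-1-(6-hydroxy-2,3,4-trimethoxyphenyl)prop-2-en-1-one F1. Brief treatment with HCl in CH2Cl2 should cyclise it, with loss of dimethylamine, to 5,6,7-trimethoxy-4H-chromen-4-one F2. Palladium-catalysed asymmetric 1,4-addition of commercial 3,4-dimethoxyphenylboronic acid should then give 12 directly. The conditions would be Pd(OCOCF3)2, the tert-butyl pyridinooxazoline ligand of the enantiomeric series that leads to 2S, NH4PF6, H2O, ClCH2CH2Cl, 60 °C.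

Step 4. The chelated, hindered ortho-acyl aryloxide may attack slowly. That would allow attack at the unsubstituted allyl terminus, or re-ionisation of the electron-rich branched ether, with erosion of regio- and enantioselectivity. The fallback sets out from 3 (through its sodium salt 8) and returns at 9; the stereocentre is obtained by resolution and transferred stereospecifically.
- CH2=CHMgBr added to commercial 3,4-dimethoxybenzaldehyde (THF, 0 °C) should give racemic 1-(3,4-dimethoxyphenyl)prop-2-en-1-ol F3.
- Lipase-catalysed acylation (Novozym 435, vinyl acetate, MTBE, 30 °C, stopped near half conversion) should leave (S)-1-(3,4-dimethoxyphenyl)prop-2-en-1-ol F4, given the usual preference of this enzyme for the R enantiomer of 1-arylalkanols. The by-product (R)-1-(3,4-dimethoxyphenyl)prop-2-en-1-yl acetate F5 is separated and discarded.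
- ClCO2Me and pyridine (CH2Cl2, 0 °C) should convert F4 into (S)-1-(3,4-dimethoxyphenyl)prop-2-en-1-yl methyl carbonate F6.
- Rhodium-catalysed allylic etherification of F6 with 8 (RhCl(PPh3)3, P(OMe)3, THF, 0 °C → rt) should give 9. This reaction is known to take ortho-substituted aryloxides at the substituted allyl terminus with overall retention.

Step 7. Acid-promoted opening of ring C may compete with slow C3 protonation of the robust tert-butyldimethylsilyl enol ether. Ionisation at the benzylic C2–O1 bond, or reversible opening to the 2'-hydroxychalcone, would racemise C2. The fallback sets out from 9 and returns at 12; it changes the protecting-group plan so that the last cleavage needs only a weak acid. TESOTf and Et3N (CH2Cl2, −78 °C) should give triethyl({1-[2-{[(1S)-1-(3,4-dimethoxyphenyl)prop-2-en-1-yl]oxy}-4,5,6-trimethoxyphenyl]ethenyl}oxy)silane F7. The metathesis of step 6 should convert it into (2S)-2-(3,4-dimethoxyphenyl)-5,6,7-trimethoxy-4-(triethylsilyloxy)-2H-chromene F8. AcOH–THF–H2O at 0 °C to rt should then release 12 under conditions too mild to ionise the C2–O1 bond.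

Further compounds
F1 | step 6 | (E)-3-(dimethylamino)-1-(6-hydroxy-2,3,4-trimethoxyphenyl)prop-2-en-1-one | CN(C)/C=C/C(=O)c1c(O)cc(OC)c(OC)c1OC
F2 | step 6 | 5,6,7-trimethoxy-4H-chromen-4-one | COc1cc2occc(=O)c2c(OC)c1OC
F3 | step 4 | racemic 1-(3,4-dimethoxyphenyl)prop-2-en-1-ol | COc1ccc(C(O)C=C)cc1OC
F4 | step 4 | (S)-1-(3,4-dimethoxyphenyl)prop-2-en-1-ol | COc1ccc([C@@H](O)C=C)cc1OC
F5 | step 4 | (R)-1-(3,4-dimethoxyphenyl)prop-2-en-1-yl acetate | COc1ccc([C@H](OC(C)=O)C=C)cc1OC
F6 | step 4 | (S)-1-(3,4-dimethoxyphenyl)prop-2-en-1-yl methyl carbonate | COc1ccc([C@@H](OC(=O)OC)C=C)cc1OC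
F7 | step 7 | triethyl({1-[2-{[(1S)-1-(3,4-dimethoxyphenyl)prop-2-en-1-yl]oxy}-4,5,6-trimethoxyphenyl]ethenyl}oxy)silane | COc1ccc([C@@H](Oc2cc(OC)c(OC)c(OC)c2C(=C)O[Si](CC)(CC)CC)C=C)cc1OC
F8 | step 7 | (2S)-2-(3,4-dimethoxyphenyl)-5,6,7-trimethoxy-4-(triethylsilyloxy)-2H-chromene | COc1ccc([C@@H]2C=C(O[Si](CC)(CC)CC)c3c(cc(OC)c(OC)c3OC)O2)cc1OC
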